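**Plan**

1. The last disconnections remove the three benzyl groups, the ring B acetal, the ring A C3–CHO bond and the ring A O4–CH3 bond, leading back to a protected orsellinate depside.
2. Ring A is then opened at its C1–C6 bond: its acyl-bearing C1, C2–OH, C4–O and C6–CH3 correspond to C2, C3, C5 and C7 of a linear 3,5,7-trioxooctanoate whose ester group is already the complete ring B, so an aldol condensation can close ring A on the preformed ester.
3. The depside O–C(=O) bond is cut next into the ring B phenol and an acylketene, which comes from a diketo-dioxinone assembled from 2,2,6-trimethyl-4H-1,3-dioxin-4-one and two acetyl units.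
4. Ring B derives from orsellinic acid by C3 formylation and C5 iodination/hydroxylation, with O2 and O4 as benzyl ethers, the acid as benzyl ester and the aldehyde as dioxolane.
5. Forward: ring B is completed (steps 1–6), the chain is made (steps 7–8) and attached (step 9), ring A arises in step 10 and is then methylated and formylated before deprotection (steps 11–14).
6. The target has no stereocentre, so no stereochemistry has to be set.

Key step: step 10

Remark: intermediates 3 and 20 are racemic or diastereomeric mixtures whose stereocentres are lost in the same flask, so they are drawn without configuration.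

**Route**

Step 1
Reactants: 1 orsellinic acid
Product: 2 benzyl 2,4-dihydroxy-6-methylbenzoate
Conditions: BnBr, KHCO3, DMF, rt
Reagents that add atoms: benzyl bromide, BrCc1ccccc1
Why: Carboxylate O-alkylation (SN2) is selective because KHCO3 deprotonates only the acid and leaves both phenols untouched, and room temperature avoids decarboxylation of the acid.

Step 2
Reactants: 2 benzyl 2,4-dihydroxy-6-methylbenzoate
Product: 4 benzyl 3-formyl-2,4-dihydroxy-6-methylbenzoate, via chloro ether 3 (not isolated)
Conditions: TiCl4, Cl2CHOMe, CH2Cl2, -10 to 0 °C; then aq. HCl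
Reagents that add atoms: dichloromethyl methyl ether, COC(Cl)Cl; water, O
Why: Rieche formylation, in which the TiCl4-bound salicylate should direct the electrophile to C3, the carbon ortho to both phenol oxygens, so that hydrolysis gives the doubly hydrogen-bonded aldehyde; any C5 isomer would be removed by crystallisation.

Step 3
Reactants: 4 benzyl 3-formyl-2,4-dihydroxy-6-methylbenzoate
Product: 5 benzyl 3-formyl-2,4-dihydroxy-5-iodo-6-methylbenzoate
Conditions: N-iodosuccinimide, cat. CF3CO2H, MeCN, 0 °C to rt
Reagents that add atoms: N-iodosuccinimide, O=C1CCC(=O)N1I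
Why: Electrophilic aromatic iodination can only occur at C5, the last free ring carbon, which is ortho to the C4 hydroxyl and para to the C2 hydroxyl (the site at which haematommate esters are known to be halogenated).

Step 4
Reactants: 5 benzyl 3-formyl-2,4-dihydroxy-5-iodo-6-methylbenzoate
Product: 6 benzyl 2,4-bis(benzyloxy)-3-formyl-5-iodo-6-methylbenzoate
Conditions: BnBr, K2CO3, DMF, 60 °C
Reagents that add atoms: benzyl bromide, BrCc1ccccc1
Why: Williamson ether synthesis, in which warm K2CO3/DMF should break the hydrogen bonds of both chelated phenols and benzylate them, the molecule offering no other nucleophile.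

Step 5
Reactants: 6 benzyl 2,4-bis(benzyloxy)-3-formyl-5-iodo-6-methylbenzoate
Product: 7 benzyl 2,4-bis(benzyloxy)-3-(1,3-dioxolan-2-yl)-5-iodo-6-methylbenzoate
Conditions: HOCH2CH2OH, cat. p-TsOH, PhMe, reflux, Dean–Stark trap
Reagents that add atoms: ethane-1,2-diol, OCCO
Why: Acid-catalysed acetalisation with azeotropic removal of water masks the aldehyde against the arylmagnesium reagent of step 6 and against the enolates of steps 9 to 12.

Step 6
Reactants: 7 benzyl 2,4-bis(benzyloxy)-3-(1,3-dioxolan-2-yl)-5-iodo-6-methylbenzoate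
Product: 10 benzyl 2,4-bis(benzyloxy)-3-(1,3-dioxolan-2-yl)-5-hydroxy-6-methylbenzoate, via arylmagnesium chloride 8 (not isolated), via dimethyl arylboronate 9 (not isolated)
Conditions: i-PrMgCl·LiCl, THF, -40 °C; B(OMe)3, -40 to 0 °C; 30% H2O2, aq. NaOH, 0 °C
Reagents that add atoms: hydrogen peroxide, OO
Why: Iodine–magnesium exchange with i-PrMgCl·LiCl is fast on aryl iodides at low temperature and should spare the di-ortho-substituted benzyl ester, and borylation followed by boronate oxidation then delivers the phenol with O5 free while O2 and O4 stay benzylated.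

Step 7
Reactants: 11 2,2,6-trimethyl-4H-1,3-dioxin-4-one; 12 acetyl chloride
Product: 14 2,2-dimethyl-6-(2-oxopropyl)-4H-1,3-dioxin-4-one, via lithium dienolate 13 (not isolated)
Conditions: LiN(SiMe3)2, THF, -78 °C; then 12 (0.5 equiv), -78 °C; aq. NH4Cl
Reagents that add atoms: none
Why: Claisen-type C-acylation of the vinylogous lithium dienolate at its terminal carbon, in which the second equivalent of enolate takes up the proton of the more acidic product.

Step 8
Reactants: 14 2,2-dimethyl-6-(2-oxopropyl)-4H-1,3-dioxin-4-one; 15 N-methoxy-N-methylacetamide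
Product: 17 6-(2,4-dioxopentyl)-2,2-dimethyl-4H-1,3-dioxin-4-one, via dilithium dianion 16 (not isolated)
Conditions: LiN(i-Pr)2 (2.2 equiv), THF, -78 °C; then 15, -78 to -20 °C; aq. NH4Cl
Reagents that add atoms: none
Why: Acylation of a β-dicarbonyl-type dianion at its more reactive terminal carbon by a Weinreb amide, whose chelated tetrahedral intermediate should prevent over-addition.

Step 9
Reactants: 17 6-(2,4-dioxopentyl)-2,2-dimethyl-4H-1,3-dioxin-4-one; 10 benzyl 2,4-bis(benzyloxy)-3-(1,3-dioxolan-2-yl)-5-hydroxy-6-methylbenzoate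
Product: 19 benzyl 2,4-bis(benzyloxy)-3-(1,3-dioxolan-2-yl)-6-methyl-5-[(3,5,7-trioxooctanoyl)oxy]benzoate, via acylketene 18 (not isolated)
Conditions: PhMe, 110 °C, slow addition of 17 to 10; concentrated and used crude
Reagents that add atoms: none
Why: Thermal retro-[4+2] fragmentation of the dioxinone releases acetone and an acylketene that adds the phenol O–H under neutral conditions, so the hindered depside ester forms without activating any hindered benzoic acid, and slow addition keeps the phenol in excess over the ketene.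

Step 10
Reactants: 19 benzyl 2,4-bis(benzyloxy)-3-(1,3-dioxolan-2-yl)-6-methyl-5-[(3,5,7-trioxooctanoyl)oxy]benzoate
Product: 21 benzyl 2,4-bis(benzyloxy)-5-[(2,4-dihydroxy-6-methylbenzoyl)oxy]-3-(1,3-dioxolan-2-yl)-6-methylbenzoate, via aldol adduct 20 (not isolated)
Conditions: Et3N, CH2Cl2, 0 °C to rt; then pH 5 phosphate buffer
Reagents that add atoms: none
Why: Et3N enolises the chain, and chain C2, flanked by the ester and the C3 ketone, should add to the C7 methyl ketone in an intramolecular aldol reaction to give cyclohexanedione 20, which loses water by E1cB elimination and tautomerises to the 2,4-dihydroxy-6-methylbenzoate. The closest known reaction is the base-induced aldol aromatization of 3,5,7-trioxo alkyl esters made by alcohol capture of dioxinone-derived acylketenes (resorcylate synthesis), the laboratory counterpart of orsellinate biosynthesis. Ring A closes in a 6-(enolendo)-exo-trig mode by forming the bond between ring A C1 and C6 (chain C2 to C7). No stereocentre remains, since the two centres of 20 are uncontrolled and are erased on aromatization. The step needs chemoselectivity for this aldol over acyl transfer from the aryl ester (attack of chain C6 or of the C5 enol oxygen on C1, which would expel the ring B phenoxide) and over the alternative C8-to-C3 aldol. The electron-rich, benzyl-ether-substituted ring B is a poor leaving group and its two ortho substituents (benzyloxy and methyl) shield the ester carbonyl, while the methyl ketone is the most electrophilic carbonyl, C2 is far more acidic than C8, and irreversible aromatization drains the aldol pathway.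

Step 11
Reactants: 21 benzyl 2,4-bis(benzyloxy)-5-[(2,4-dihydroxy-6-methylbenzoyl)oxy]-3-(1,3-dioxolan-2-yl)-6-methylbenzoate
Product: 22 benzyl 2,4-bis(benzyloxy)-3-(1,3-dioxolan-2-yl)-5-[(2-hydroxy-4-methoxy-6-methylbenzoyl)oxy]-6-methylbenzoate
Conditions: MeI, K2CO3, acetone, rt
Reagents that add atoms: iodomethane, CI
Why: Williamson methylation should be selective for the ring A C4 hydroxyl, because the C2 hydroxyl is hydrogen-bonded to the ester carbonyl and much less nucleophilic, as is usual for orsellinate esters.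

Step 12
Reactants: 22 benzyl 2,4-bis(benzyloxy)-3-(1,3-dioxolan-2-yl)-5-[(2-hydroxy-4-methoxy-6-methylbenzoyl)oxy]-6-methylbenzoate
Product: 24 benzyl 2,4-bis(benzyloxy)-3-(1,3-dioxolan-2-yl)-5-[(3-formyl-2-hydroxy-4-methoxy-6-methylbenzoyl)oxy]-6-methylbenzoate, via hydroxymethyl phenol 23 (not isolated)
Conditions: (CH2O)n, MgCl2, Et3N, MeCN, reflux
Reagents that add atoms: paraformaldehyde (as formaldehyde), C=O
Why: Magnesium-mediated ortho-formylation (Casnati–Skattebøl), in which the phenoxide formed with MgCl2 and Et3N delivers formaldehyde only to an ortho carbon, ring A C3 being the single ortho position that bears hydrogen, and a second formaldehyde oxidises the benzylic alkoxide by hydride transfer, while the basic medium should leave acetal, benzyl groups and depside ester intact and the fully substituted ring B cannot react.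

Step 13
Reactants: 24 benzyl 2,4-bis(benzyloxy)-3-(1,3-dioxolan-2-yl)-5-[(3-formyl-2-hydroxy-4-methoxy-6-methylbenzoyl)oxy]-6-methylbenzoate
Product: 25 benzyl 2,4-bis(benzyloxy)-3-formyl-5-[(3-formyl-2-hydroxy-4-methoxy-6-methylbenzoyl)oxy]-6-methylbenzoate
Conditions: 1 M aq. HCl, THF, rt
Reagents that add atoms: water, O
Why: Acid-catalysed acetal hydrolysis, which should be fast for the electron-rich 2,6-dialkoxyaryl dioxolane under dilute acid that does not touch the hindered esters.

Step 14
Reactants: 25 benzyl 2,4-bis(benzyloxy)-3-formyl-5-[(3-formyl-2-hydroxy-4-methoxy-6-methylbenzoyl)oxy]-6-methylbenzoate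
Product: 26 target
Conditions: H2 (1 atm), 10% Pd/C, EtOAc, rt
Reagents that add atoms: none
Why: Catalytic hydrogenolysis should cleave the benzyl ester and both benzyl ethers faster than it reduces the formyl groups, which become hydrogen-bonded salicylaldehyde-type aldehydes as the phenols are released, provided the reaction is stopped after three equivalents of H2.

**Compound list**

1 | orsellinic acid (2,4-dihydroxy-6-methylbenzoic acid) | Cc1cc(O)cc(O)c1C(=O)O | starting material
2 | benzyl 2,4-dihydroxy-6-methylbenzoate | Cc1cc(O)cc(O)c1C(=O)OCc1ccccc1 | intermediate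
3 | benzyl 3-[chloro(methoxy)methyl]-2,4-dihydroxy-6-methylbenzoate (racemic, TiCl4-bound) | COC(Cl)c1c(O)cc(C)c(C(=O)OCc2ccccc2)c1O | intermediate (not isolated)
4 | benzyl 3-formyl-2,4-dihydroxy-6-methylbenzoate | O=Cc1c(O)cc(C)c(C(=O)OCc2ccccc2)c1O | intermediate
5 | benzyl 3-formyl-2,4-dihydroxy-5-iodo-6-methylbenzoate | O=Cc1c(O)c(I)c(C)c(C(=O)OCc2ccccc2)c1O | intermediate
6 | benzyl 2,4-bis(benzyloxy)-3-formyl-5-iodo-6-methylbenzoate | O=Cc1c(OCc2ccccc2)c(I)c(C)c(C(=O)OCc2ccccc2)c1OCc1ccccc1 | intermediate
7 | benzyl 2,4-bis(benzyloxy)-3-(1,3-dioxolan-2-yl)-5-iodo-6-methylbenzoate | Cc1c(I)c(OCc2ccccc2)c(C2OCCO2)c(OCc2ccccc2)c1C(=O)OCc1ccccc1 | intermediate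
8 | arylmagnesium chloride from 7 (MgCl in place of iodine at C5) | Cc1c([Mg]Cl)c(OCc2ccccc2)c(C2OCCO2)c(OCc2ccccc2)c1C(=O)OCc1ccccc1 | intermediate (not isolated)
9 | benzyl 2,4-bis(benzyloxy)-5-(dimethoxyboranyl)-3-(1,3-dioxolan-2-yl)-6-methylbenzoate | COB(OC)c1c(C)c(C(=O)OCc2ccccc2)c(OCc2ccccc2)c(C2OCCO2)c1OCc1ccccc1 | intermediate (not isolated)
10 | benzyl 2,4-bis(benzyloxy)-3-(1,3-dioxolan-2-yl)-5-hydroxy-6-methylbenzoate | Cc1c(O)c(OCc2ccccc2)c(C2OCCO2)c(OCc2ccccc2)c1C(=O)OCc1ccccc1 | intermediate
11 | 2,2,6-trimethyl-4H-1,3-dioxin-4-one | CC1=CC(=O)OC(C)(C)O1 | starting material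
12 | acetyl chloride | CC(=O)Cl | starting material
13 | lithium 2,2-dimethyl-6-methylidene-6H-1,3-dioxin-4-olate | [Li+].C=C1C=C([O-])OC(C)(C)O1 | intermediate (not isolated)
14 | 2,2-dimethyl-6-(2-oxopropyl)-4H-1,3-dioxin-4-one | CC(=O)CC1=CC(=O)OC(C)(C)O1 | intermediate
15 | N-methoxy-N-methylacetamide | CC(=O)N(C)OC | starting material
16 | dilithium dianion of 14 (bis-enolate) | [Li+].[Li+].C=C([O-])C=C1C=C([O-])OC(C)(C)O1 | intermediate (not isolated)
17 | 6-(2,4-dioxopentyl)-2,2-dimethyl-4H-1,3-dioxin-4-one | CC(=O)CC(=O)CC1=CC(=O)OC(C)(C)O1 | intermediate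
18 | 3,5,7-trioxooct-1-en-1-one (acylketene) | CC(=O)CC(=O)CC(=O)C=C=O | intermediate (not isolated)
19 | benzyl 2,4-bis(benzyloxy)-3-(1,3-dioxolan-2-yl)-6-methyl-5-[(3,5,7-trioxooctanoyl)oxy]benzoate | CC(=O)CC(=O)CC(=O)CC(=O)Oc1c(C)c(C(=O)OCc2ccccc2)c(OCc2ccccc2)c(C2OCCO2)c1OCc1ccccc1 | intermediate
20 | benzyl 2,4-bis(benzyloxy)-3-(1,3-dioxolan-2-yl)-5-[(2-hydroxy-2-methyl-4,6-dioxocyclohexane-1-carbonyl)oxy]-6-methylbenzoate (diastereomer mixture) | CC1(O)CC(=O)CC(=O)C1C(=O)Oc1c(C)c(C(=O)OCc2ccccc2)c(OCc2ccccc2)c(C2OCCO2)c1OCc1ccccc1 | intermediate (not isolated)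
21 | benzyl 2,4-bis(benzyloxy)-5-[(2,4-dihydroxy-6-methylbenzoyl)oxy]-3-(1,3-dioxolan-2-yl)-6-methylbenzoate | Cc1cc(O)cc(O)c1C(=O)Oc1c(C)c(C(=O)OCc2ccccc2)c(OCc2ccccc2)c(C2OCCO2)c1OCc1ccccc1 | intermediate
22 | benzyl 2,4-bis(benzyloxy)-3-(1,3-dioxolan-2-yl)-5-[(2-hydroxy-4-methoxy-6-methylbenzoyl)oxy]-6-methylbenzoate | COc1cc(C)c(C(=O)Oc2c(C)c(C(=O)OCc3ccccc3)c(OCc3ccccc3)c(C3OCCO3)c2OCc2ccccc2)c(O)c1 | intermediate
23 | benzyl 2,4-bis(benzyloxy)-3-(1,3-dioxolan-2-yl)-5-{[2-hydroxy-3-(hydroxymethyl)-4-methoxy-6-methylbenzoyl]oxy}-6-methylbenzoate (as magnesium alkoxide) | COc1cc(C)c(C(=O)Oc2c(C)c(C(=O)OCc3ccccc3)c(OCc3ccccc3)c(C3OCCO3)c2OCc2ccccc2)c(O)c1CO | intermediate (not isolated)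
24 | benzyl 2,4-bis(benzyloxy)-3-(1,3-dioxolan-2-yl)-5-[(3-formyl-2-hydroxy-4-methoxy-6-methylbenzoyl)oxy]-6-methylbenzoate | COc1cc(C)c(C(=O)Oc2c(C)c(C(=O)OCc3ccccc3)c(OCc3ccccc3)c(C3OCCO3)c2OCc2ccccc2)c(O)c1C=O | intermediate
25 | benzyl 2,4-bis(benzyloxy)-3-formyl-5-[(3-formyl-2-hydroxy-4-methoxy-6-methylbenzoyl)oxy]-6-methylbenzoate | COc1cc(C)c(C(=O)Oc2c(C)c(C(=O)OCc3ccccc3)c(OCc3ccccc3)c(C=O)c2OCc2ccccc2)c(O)c1C=O | intermediate
26 | 3-formyl-5-[(3-formyl-2-hydroxy-4-methoxy-6-methylbenzoyl)oxy]-2,4-dihydroxy-6-methylbenzoic acid | COc1cc(C)c(C(=O)Oc2c(C)c(C(=O)O)c(O)c(C=O)c2O)c(O)c1C=O | target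

**Count and risks**

Total step count: 14. Longest linear sequence: 12 steps (steps 1–6 and 9–14, from orsellinic acid 1); the chain branch (steps 7–8) joins at step 9.

Steps most likely to fail:

1. Step 10. Once the chain is enolised, it may transfer its acyl group intramolecularly instead of undergoing the aldol reaction (C-acylation by chain C6 or lactonisation through the C5 enol oxygen), which would eject the ring B phenoxide and destroy the depside linkage. The fallback gives up the chain cyclisation and uses a classical acid chloride esterification with a preformed ring A; it sets out from 1 and phenol 10 and returns at 21. Orsellinic acid 1 would be acetylated (Ac2O, pyridine) to 2,4-diacetoxy-6-methylbenzoic acid F1 and converted with (COCl)2 and cat. DMF into 2,4-diacetoxy-6-methylbenzoyl chloride F2. Coupling with 10 (Et3N, DMAP, CH2Cl2) would give benzyl 2,4-bis(benzyloxy)-5-[(2,4-diacetoxy-6-methylbenzoyl)oxy]-3-(1,3-dioxolan-2-yl)-6-methylbenzoate F3. Its two aryl acetates would then be removed with NH3 in MeOH at 0 °C, conditions under which the di-ortho-substituted depside and benzyl esters should react far more slowly, to give 21.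

2. Step 9. The acylketene may close onto its own C5 enol oxygen to a pyranone faster than the hindered phenol captures it, so that the chain is consumed without ester formation. The fallback inverts the order of aromatization and ester formation; it sets out from 17 and returns at 21. Treatment of 17 with Et3N in CH2Cl2 should bring about the same aldol aromatization on the dioxinone and give 7-hydroxy-2,2,5-trimethyl-4H-1,3-benzodioxin-4-one F4. Irradiation of F4 at 300 nm in CH2Cl2 in the presence of 10 would release acetone and the quinone ketene 5-hydroxy-3-methyl-6-(oxomethylidene)cyclohexa-2,4-dien-1-one F5 (not isolated). F5 has no destructive internal pathway, since it can only recombine with acetone, and its capture by 10 gives 21.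

3. Step 12. The chelated, ester-deactivated phenoxide of ring A may be too weak a nucleophile to take up formaldehyde, and prolonged heating with base could then cleave the depside ester. The fallback replaces the magnesium-templated process by a Lewis-acid electrophilic formylation after deliberate removal of the acid-labile acetal; it sets out from 22 and returns at 25. Hydrolysis of 22 (1 M aq. HCl, THF) would give benzyl 2,4-bis(benzyloxy)-3-formyl-5-[(2-hydroxy-4-methoxy-6-methylbenzoyl)oxy]-6-methylbenzoate F6. Rieche formylation of F6 (TiCl4, Cl2CHOMe, CH2Cl2, -20 °C) should be directed by the TiCl4-bound salicylate to ring A C3 and pass through benzyl 2,4-bis(benzyloxy)-5-({3-[chloro(methoxy)methyl]-2-hydroxy-4-methoxy-6-methylbenzoyl}oxy)-3-formyl-6-methylbenzoate F7 (not isolated), which is hydrolysed to 25 on aqueous work-up. Any benzyl ether lost to the Lewis acid would be of no consequence, because step 14 removes all benzyl groups.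

**Further compounds**

F1 | step 10 | 2,4-diacetoxy-6-methylbenzoic acid | CC(=O)Oc1cc(C)c(C(=O)O)c(OC(C)=O)c1
F2 | step 10 | 2,4-diacetoxy-6-methylbenzoyl chloride | CC(=O)Oc1cc(C)c(C(=O)Cl)c(OC(C)=O)c1
F3 | step 10 | benzyl 2,4-bis(benzyloxy)-5-[(2,4-diacetoxy-6-methylbenzoyl)oxy]-3-(1,3-dioxolan-2-yl)-6-methylbenzoate | CC(=O)Oc1cc(C)c(C(=O)Oc2c(C)c(C(=O)OCc3ccccc3)c(OCc3ccccc3)c(C3OCCO3)c2OCc2ccccc2)c(OC(C)=O)c1
F4 | step 9 | 7-hydroxy-2,2,5-trimethyl-4H-1,3-benzodioxin-4-one | Cc1cc(O)cc2OC(C)(C)OC(=O)c12
F5 | step 9 | 5-hydroxy-3-methyl-6-(oxomethylidene)cyclohexa-2,4-dien-1-one | O=C=C1C(C)=CC(O)=CC1=O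
F6 | step 12 | benzyl 2,4-bis(benzyloxy)-3-formyl-5-[(2-hydroxy-4-methoxy-6-methylbenzoyl)oxy]-6-methylbenzoate | COc1cc(C)c(C(=O)Oc2c(C)c(C(=O)OCc3ccccc3)c(OCc3ccccc3)c(C=O)c2OCc2ccccc2)c(O)c1
F7 | step 12 | benzyl 2,4-bis(benzyloxy)-5-({3-[chloro(methoxy)methyl]-2-hydroxy-4-methoxy-6-methylbenzoyl}oxy)-3-formyl-6-methylbenzoate | COC(Cl)c1c(OC)cc(C)c(C(=O)Oc2c(C)c(C(=O)OCc3ccccc3)c(OCc3ccccc3)c(C=O)c2OCc2ccccc2)c1O
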